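**Assumptions:** High-ee (+)-verbenone and arene 12 are not treated as stock items, so each is made in one step from a cheap commercial precursor.

**Numbering (clerodane style):** C1–C2–C3(=CMe2)–C4(chain)–C5(Me)–C6–C7–C8–C9–C10(H). C11 is the benzylic CH2. α is the face carrying the C5 methyl.

## Retrosynthetic overview
1. The quinone comes from CAN oxidation of the hydroquinone dimethyl ether. The C8 methyl comes from a C8 ketone by methylenation and hydrogenation.
2. Key disconnection, C9–C11 together with C10–H: light-driven α-hydrobenzylation of bicyclic enone 10 with the benzylic C–H of symmetric 2,5-dimethoxy-m-xylene 12.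
3. Ring B comes from an ethyl vinyl ketone Michael/aldol annulation. The C3 isopropylidene comes from cleaving the pinane cyclobutane, whose CMe2 bridge becomes =CMe2.
4. Ring A and the C4 propanoic acid chain come from (+)-verbenone plus glyoxylic acid (vinylogous aldol), followed by bridge-directed hydrogenation. Verbenone comes from (+)-α-pinene.
5. Ring order: ring A (bought as the pinane six-ring), then ring B, then cyclobutane opening, then arene attachment, then the quinone.

## Route

**Step 1**
Reactants: 1 (1R,5R)-(+)-α-pinene
Product: 2 (1R,5R)-(+)-verbenone
Conditions: t-BuOOH, Cl4NHPI (20 mol %), pyridine, LiClO4, acetone, RVC(+)/RVC(−), constant current, rt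
Reagents that add atoms: tert-butyl hydroperoxide, CC(C)(C)OO (ketone O)
Why: N-oxyl-mediated electrochemical allylic C–H oxidation converts the only ring allylic CH2 into the enone and leaves both bridgehead stereocentres untouched.

**Step 2**
Reactants: 2 (+)-verbenone; 3 glyoxylic acid (monohydrate)
Product: 4 (E)-3-(6,6-dimethyl-4-oxobicyclo[3.1.1]hept-2-en-2-yl)acrylic acid (bridgeheads as in 2)
Conditions: KOH (4 equiv), MeOH–H2O, 0 → 50 °C; then aq HCl to pH 2
Reagents that add atoms: glyoxylic acid, O=CC(=O)O
Why: Vinylogous aldol (Claisen–Schmidt-type) condensation works because the bridgehead α′-position cannot enolise, α-aldol is reversible, and only the γ-adduct at the vinylic methyl can dehydrate to the conjugated dienone, as verbenone does with non-enolisable aldehydes.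

**Step 3**
Reactants: 4
Product: 5 3-(6,6-dimethyl-4-oxobicyclo[3.1.1]heptan-2-yl)propanoic acid, chain cis (syn) to the CMe2 bridge
Conditions: H2 (1 atm), 10% Pd/C, EtOAc, rt
Reagents that add atoms: none
Why: Catalytic hydrogenation of both C=C bonds delivers H2 to the ring alkene from the face opposite the CMe2 bridge (as in verbenone → cis-verbanone), which sets C4 (H β, chain α) at a non-enolisable position.

**Step 4**
Reactants: 5
Product: 6 3-(3,6,6-trimethyl-4-oxobicyclo[3.1.1]heptan-2-yl)propanoic acid (C3-Me anti to the bridge is the major epimer)
Conditions: LDA (2.2 equiv), THF, −78 °C; MeI (1.1 equiv), −78 → 0 °C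
Reagents that add atoms: iodomethane, CI
Why: Enolate alkylation of the carboxylate/enolate dianion is regiospecific because the ketone can only enolise away from the bridgehead, and the new centre is re-enolised in Step 5 so its configuration does not matter.

**Step 5**
Reactants: 6; 7 ethyl vinyl ketone (pent-1-en-3-one)
Product: 8 3-[3,6,6-trimethyl-4-oxo-3-(3-oxopentyl)bicyclo[3.1.1]heptan-2-yl]propanoic acid (oxopentyl anti; C3-Me and acid chain syn to the bridge)
Conditions: KOt-Bu (1.2 equiv), t-BuOH–THF, 0 °C; slow addition of 7
Reagents that add atoms: ethyl vinyl ketone, C=CC(=O)CC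
Why: Michael addition of the only possible enolate occurs on the open face, anti to both the CMe2 bridge and the C4 chain, which sets quaternary C5 (C6 β, Me α).

**Step 6**
Reactants: 8
Product: 9 3-[6-(2-chloropropan-2-yl)-2-methyl-3-oxo-2-(3-oxopentyl)cyclohexyl]propanoic acid (acid chain, C2-Me and chloropropyl all cis)
Conditions: HCl (g, sat.), AcOH, 15 °C
Reagents that add atoms: hydrogen chloride, Cl
Why: Acid-induced, strain-driven cleavage of the cyclobutane bond α,β to the ketone (the nopinone-type opening used in pinane-to-nootkatone chemistry) gives the enol and a tertiary cation that chloride traps, and any chloro-enone already cyclised converges in Step 7.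

**Step 7**
Reactants: 9
Product: 10 3-[(1R,8aS)-5,8a-dimethyl-6-oxo-2-(propan-2-ylidene)-1,2,3,4,6,7,8,8a-octahydronaphthalen-1-yl]propanoic acid (chain cis to the angular Me)
Conditions: KOH (5 equiv), EtOH, reflux; then H3O+
Reagents that add atoms: none
Why: Intramolecular aldol condensation (the closing half of a Robinson annulation) forms ring B while the small base effects Zaitsev-selective E2 loss of HCl, helped by relief of the syn-axial CMe2Cl/C5-Me clash, and C4 and C5 are non-enolisable so they are unaffected.

**Step 8** (branch)
Reactants: 11 2,6-dimethylhydroquinone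
Product: 12 2,5-dimethoxy-1,3-dimethylbenzene
Conditions: MeI (3 equiv), K2CO3, acetone, reflux, N2
Reagents that add atoms: iodomethane, CI
Why: Williamson O-methylation gives a C2-symmetric arene whose two methyl groups are equivalent, so there is no regiochemical issue in Step 9.

**Step 9** (key step)
Reactants: 10; 12
Product: 13 C8-ketone, trans-decalin: C9 carries the 2,5-dimethoxy-3-methylbenzyl group (β) and Me (α); H-10 β; C5-Me α; C4 chain α; C3 isopropylidene
Conditions: hν (365 nm LEDs), degassed, 12 as medium (about 20 equiv, recovered by distillation), thin film or flow, 20 °C, run to about 70% conversion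
Reagents that add atoms: 12, COc1cc(C)c(OC)c(C)c1
Why: Proposed new method: exciting only the enone n→π* tail populates the twisted ³(π,π*) state (placed below ³n,π* by the tetrasubstituted C=C; electron transfer from 12 is about 0.4 eV uphill), its β-carbon C10 abstracts a benzylic H from 12 on the face anti to the axial C5-Me, and the tertiary α-keto radical at C9 then couples C–C with the benzyl radical on the same open β-face, giving net α-selective hydrobenzylation that forms C9–C11 and sets the C9 quaternary centre and the trans H-10; the closest known reaction type is photoaddition of solvent toluene to steroidal and octalone enones to give α-benzyl saturated ketones, which has not been shown for an α-substituted enone (quaternary carbon) or for a functionalised arene as a fragment-coupling partner.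

**Step 10**
Reactants: 13
Product: 14 C8 exocyclic-methylene analogue of 13
Conditions: Ph3PCH3Br (6 equiv), KOt-Bu (5.5 equiv), toluene, 90 °C; acidic work-up
Reagents that add atoms: methyltriphenylphosphonium bromide (as Ph3P=CH2), C[P+](c1ccccc1)(c1ccccc1)c1ccccc1.[Br-]
Why: Wittig methylenation of the hindered ketone next to C9 has precedent in avarane and clerodane decalones, and the excess ylide simply carries the carboxylate.

**Step 11**
Reactants: 14
Product: 15 hydroquinone dimethyl ether of the target (C8-Me α, equatorial; H-8 β)
Conditions: H2 (1 atm), 10% Pd/C, EtOAc, rt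
Reagents that add atoms: none
Why: Heterogeneous hydrogenation reduces only the 1,1-disubstituted alkene (the tetrasubstituted isopropylidene is inert) and delivers H from the β-face, anti to the axial C9 and C5 methyls, which sets C8.

**Step 12**
Reactants: 15
Product: 16 target
Conditions: CAN (2.5 equiv), MeCN–H2O (2:1), 0 °C, 20 min
Reagents that add atoms: water, O (quinone oxygens)
Why: Oxidative demethylation of the 1,4-dimethoxyarene gives the p-quinone, and the short cold reaction spares the alkene, the acid and all stereocentres.

## Compound list
| No. | Name | SMILES | Role |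
|---|---|---|---|
| 1 | (1R,5R)-(+)-α-pinene | `CC1=CC[C@@H]2C[C@H]1C2(C)C` | starting material |
| 2 | (1R,5R)-(+)-verbenone | `CC1=CC(=O)[C@@H]2C[C@H]1C2(C)C` | intermediate |
| 3 | glyoxylic acid (sold as monohydrate) | `O=CC(=O)O` | starting material |
| 4 | verbenone-derived dienone acid | `OC(=O)/C=C/C1=CC(=O)[C@@H]2C[C@H]1C2(C)C` | intermediate |
| 5 | cis-verbanone-type keto acid | `OC(=O)CC[C@H]1CC(=O)[C@@H]2C[C@H]1C2(C)C` | intermediate |
| 6 | α-methyl keto acid | `OC(=O)CC[C@H]1[C@H](C)C(=O)[C@@H]2C[C@H]1C2(C)C` | intermediate |
| 7 | ethyl vinyl ketone | `C=CC(=O)CC` | starting material |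
| 8 | Michael adduct (diketo acid) | `OC(=O)CC[C@H]1[C@](C)(CCC(=O)CC)C(=O)[C@@H]2C[C@H]1C2(C)C` | intermediate |
| 9 | ring-opened chloro diketo acid | `OC(=O)CC[C@H]1[C@](C)(CCC(=O)CC)C(=O)CC[C@H]1C(C)(C)Cl` | intermediate |
| 10 | bicyclic isopropylidene enone acid | `CC1=C2CCC(=C(C)C)[C@@H](CCC(=O)O)[C@]2(C)CCC1=O` | intermediate |
| 11 | 2,6-dimethylhydroquinone | `Cc1cc(O)cc(C)c1O` | starting material |
| 12 | 2,5-dimethoxy-1,3-dimethylbenzene | `COc1cc(C)c(OC)c(C)c1` | intermediate |
| 13 | C9-benzylated trans-decalone acid | `COc1cc(C)c(OC)c(C[C@]2(C)[C@H]3CCC(=C(C)C)[C@@H](CCC(=O)O)[C@]3(C)CCC2=O)c1` | intermediate |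
| 14 | C8-methylene acid | `COc1cc(C)c(OC)c(C[C@]2(C)[C@H]3CCC(=C(C)C)[C@@H](CCC(=O)O)[C@]3(C)CCC2=C)c1` | intermediate |
| 15 | hydroquinone dimethyl ether of the target | `COc1cc(C)c(OC)c(C[C@]2(C)[C@H]3CCC(=C(C)C)[C@@H](CCC(=O)O)[C@]3(C)CC[C@H]2C)c1` | intermediate |
| 16 | target | `CC1=CC(=O)C=C(C[C@]2(C)[C@H]3CCC(=C(C)C)[C@@H](CCC(=O)O)[C@]3(C)CC[C@H]2C)C1=O` | target |

## Step count
- **Total steps:** 12
- **Longest linear sequence:** 11 (Steps 1–7 and 9–12)

## Steps most likely to fail
1. **Step 9 (proposed new step).**
   - Risks: escape of the triplet radical pair (giving saturated ketone and bibenzyl), lumiketone or deconjugation photochemistry, and a cis ring fusion that cannot be corrected afterwards.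
   - Fallback (known chemistry, ionic rather than radical): Li/NH3 reduction of the lithium carboxylate of 10 to the trans enolate, then C-alkylation with 2,5-dimethoxy-3-methylbenzyl bromide, which gives the same 13.
2. **Step 7.**
   - Risk: E2 may favour the isopropenyl isomer, or solvolysis may intervene.
   - Fallback: eliminate unselectively with DBU, then converge both isomers with a Co(salen)/PhSiH3 MHAT one-position alkene isomerisation. This is a radical, acid-free process that stops at the tetrasubstituted alkene and does not touch C4.
3. **Step 5.**
   - Risk: the hindered tertiary enolate may add sluggishly while ethyl vinyl ketone polymerises.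
   - Fallback: replace conjugate addition with a Wichterle-type C-alkylation using 1,3-dichloropent-2-ene (a reactive allylic halide with the same facial control). Concentrated H2SO4 then unmasks the ethyl ketone and opens the cyclobutane in the same operation.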